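**Assumptions and remarks on the chemistry**

- (S)-(+)-Terpinen-4-ol is taken as the enantiomerically enriched commercial material; its carbinol carbon becomes C-3 of the target and is never touched.
- Atom numbers are those of the octahydroazulene core of the target: C-3 carbinol, C-3a and C-8a ring fusion, C-4 ester carbon, C-6 (methyl)=C-7, C-8 ketone.
- The enol ether E/Z isomers and the epimers at centres that are destroyed later (nitro-alcohol carbinol, acetal carbon, C-6 and C-8 of the nitroso acetal) are carried as mixtures; their SMILES leave these centres open.
- The stereochemical outcome of the key step (trans ring fusion, facial control by C-3) is argued from transition-state models, not demonstrated.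

## Retrosynthetic overview

1. The anisoate and the silyl ether are handled last. Ring B (seven-membered) is closed at C4–C5 by an intramolecular carbonyl-ene reaction of a C-8 methallyl ketone with a C-4 aldehyde, and the alkene is then moved into conjugation.
2. Both the ketone and the aldehyde are unmasked from one tricyclic nitroso acetal: the isoxazolidine is a masked β-hydroxy ketone, the N,O-acetal a masked aldehyde, and a Peterson elimination places the alkene.
3. Key disconnection: C8a–C3a and C7–C8 in one tandem cycloaddition. An intramolecular nitroalkene (O=N–C8=C8a) plus enol ether (C3a=C4–OMe) [4+2] closes ring A with the quaternary C-8a; the resulting nitronate then undergoes [3+2] with methallyltrimethylsilane.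
4. Enabling feature: the C-8 carbonyl carbon and the oxygen-bearing C-4 sit 1,4 across the ring-fusion bond (C8–C8a–C3a–C4), and C-6 is β to C-8. Nitro can therefore stand for C8=O, the N,O-acetal for the C-4 aldehyde and the isoxazolidine for the enone.
5. The acyclic precursor comes from (S)-terpinen-4-ol (source of C-3) by ozonolysis, Henry reaction, dehydration and enol ether formation. Ring order: A in the key step, then B.

Key step: step 6

## Route

Step 1
Reactants: 1 (S)-(+)-terpinen-4-ol
Product: 2 tert-butyldimethylsilyl ether of 1
Conditions: TBSOTf, 2,6-lutidine, CH2Cl2, 0 °C to rt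
Reagents that add atoms: tert-butyldimethylsilyl trifluoromethanesulfonate, CC(C)(C)[Si](C)(C)OS(=O)(=O)C(F)(F)F
Why: Silyl triflate silylation of the hindered tertiary alcohol, needed so that the hydroxyl cannot add to the later nitroalkene (oxa-Michael) and survives the acidic steps; no stereocentre is touched.

Step 2
Reactants: 2 tert-butyldimethylsilyl ether of 1
Product: 3 (S)-5-(tert-butyldimethylsilyloxy)-7,7-dimethoxy-5-(propan-2-yl)heptan-2-one
Conditions: O3, CH2Cl2/MeOH, −78 °C; TsOH·H2O (cat.), rt; NaHCO3, Me2S
Reagents that add atoms: ozone, [O-][O+]=O; methanol, CO
Why: Criegee ozonolysis in methanol with acid acetalisation before the reductive work-up should differentiate the termini, the aldehyde carbon being trapped as its dimethyl acetal while the methyl ketone stays free.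

Step 3
Reactants: 3 keto acetal; 4 nitromethane
Product: 5 tertiary β-nitro alcohol (5-silyloxy-7,7-dimethoxy-2-methyl-1-nitro-5-(propan-2-yl)heptan-2-ol, both C-2 epimers)
Conditions: MeNO2 (solvent), tetramethylguanidine (cat.), rt
Reagents that add atoms: none
Why: Henry (nitroaldol) addition to the methyl ketone, driven by excess nitromethane; the new carbinol centre is removed in the next step.

Step 4
Reactants: 5 tertiary β-nitro alcohol
Product: 6 (E)-nitroalkene dimethyl acetal
Conditions: MsCl, Et3N, CH2Cl2, −20 to 0 °C
Reagents that add atoms: none
Why: Mesylation (through the sulfene) and E1cB elimination should give the conjugated nitroalkene with the nitro group trans to the chain; any Z or β,γ-unsaturated isomers re-enter later through base-mediated equilibration.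

Step 5
Reactants: 6 (E)-nitroalkene dimethyl acetal
Product: 7 nitroalkene methyl enol ether (enol ether E/Z mixture)
Conditions: TMSOTf, iPr2NEt, CH2Cl2, −40 to −10 °C; aq. NaHCO3
Reagents that add atoms: none
Why: Silyl triflate ionisation of the acetal and deprotonation of the oxocarbenium ion by the hindered amine (loss of methanol) gives the electron-rich enol ether; it is used at once, and any early cycloaddition only anticipates the first half of step 6.

Step 6
Reactants: 7 nitroalkene methyl enol ether; 8 methallyltrimethylsilane
Product: 10 tricyclic nitroso acetal, via cyclic nitronate 9 (not isolated)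
Conditions: 8 (10 equiv), iPr2NEt (5 mol %), toluene, 60 then 90 °C, sealed tube
Reagents that add atoms: none
Why: On heating, the (E)-nitroalkene acts as a 4π heterodiene (O=N–C=C) toward the tethered enol ether in an inverse-electron-demand hetero-Diels–Alder reaction, forming C8a–C3a and O–C4 to give cyclic nitronate 9, which as a 1,3-dipole then adds to the 1,1-disubstituted alkene of 8 in a [3+2] cycloaddition, forming C8–C7 and O–C6; the closest known reaction type is the tandem [4+2]/[3+2] cycloaddition of nitroalkenes with an intramolecular first and an intermolecular second stage. Ring A (cyclopentane) is closed in the [4+2] through the three-atom tether in the fused mode (a 5-exo-type closure at C-3a), the 1,2-oxazine N-oxide ring by the cycloaddition itself and the isoxazolidine by the intermolecular [3+2]. C-8a and C-3a should be set by the anti (exo) fold of the tether, which puts both tether bonds equatorial on the forming oxazine and gives the trans ring fusion (H-3a trans to the C-8a methyl), and the face of the enol ether is chosen by C-3: the allylic C–OSi bond lies in the alkene plane (inside) and the isopropyl group anti to the incoming nitroalkene, so C-4 ends cis to the silyloxy group and C-8 cis to isopropyl. The acetal carbon and the isoxazolidine carbons C-6 and C-8 form as mixtures that do not matter because all three are flattened later. The step needs the regiochemistry nitroalkene β-carbon to enol ether β-carbon (secured by polarity matching and by the tether), the E nitroalkene (Z and β,γ isomers are fed in by the amine), and the [3+2] regiochemistry carbon to CH2 and oxygen to the fully substituted carbon (secured by sterics and by the polarisation of the allylsilane).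

Step 7
Reactants: 10 tricyclic nitroso acetal
Product: 11 isoxazoline aldehyde
Conditions: 0.5 M HCl, THF/H2O, rt
Reagents that add atoms: none
Why: Acid hydrolysis of the N,O-acetal should free the C-4 aldehyde and an N-hydroxy isoxazolidine that loses water to the 2-isoxazoline (the known elimination of N-oxy isoxazolidines); C-3a keeps its configuration, which is also the thermodynamically preferred one (formyl trans to both isopropyl and the C-8 branch).

Step 8
Reactants: 11 isoxazoline aldehyde
Product: 13 methallyl ketone aldehyde, via β-hydroxysilane 12 (not isolated)
Conditions: Mo(CO)6, MeCN/H2O (15:1), 80 °C; then TsOH·H2O (cat.), CH2Cl2, 0 °C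
Reagents that add atoms: water, O
Why: Reductive N–O cleavage and imine hydrolysis turn the isoxazoline into the β-hydroxy ketone, and acid-promoted Peterson elimination of the β-hydroxysilane places the alkene regiospecifically at the terminal position (C6=C5) without conjugation.

Step 9
Reactants: 13 methallyl ketone aldehyde
Product: 14 bicyclic hydroxy ketone with exocyclic methylene at C-6
Conditions: Me2AlCl, CH2Cl2, −78 to −30 °C
Reagents that add atoms: none
Why: Lewis-acid-promoted type 2 intramolecular carbonyl-ene reaction: the terminal alkene carbon C-5 attacks the activated C-4 aldehyde to close the seven-membered ring B, and a chair-like transition state with hydrogen transfer from the exocyclic methyl should place the C-4 hydroxyl equatorial, cis to H-3a.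

Step 10
Reactants: 14 bicyclic hydroxy ketone with exocyclic methylene
Product: 15 4-hydroxy enone (silyl-protected core)
Conditions: DBU (cat.), toluene, 40 °C
Reagents that add atoms: none
Why: Base-mediated alkene migration through the dienolate moves the β,γ-exocyclic double bond into conjugation, giving the thermodynamically favoured trisubstituted C6=C7 enone; the free hydroxyl is a poor leaving group, so vinylogous elimination should not compete.

Step 11
Reactants: 15 4-hydroxy enone; 16 4-methoxybenzoyl chloride
Product: 17 silyl-protected target
Conditions: pyridine, DMAP (cat.), CH2Cl2, 0 °C to rt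
Reagents that add atoms: none
Why: DMAP-catalysed acylation of the secondary alcohol with retention at C-4 under mildly basic conditions that should not trigger vinylogous β-elimination of the new ester.

Step 12
Reactants: 17 silyl-protected target
Product: 18 target, (3R,3aS,4S,8aS)-3-hydroxy-6,8a-dimethyl-8-oxo-3-(propan-2-yl)-1,2,3,3a,4,5,8,8a-octahydroazulen-4-yl 4-methoxybenzoate
Conditions: HF·pyridine, THF, 0 °C to rt
Reagents that add atoms: none
Why: Fluoride cleavage of the tertiary silyl ether under non-basic conditions leaves the ester and the enone untouched and sets free the C-3 alcohol.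

## Compound list

1 | (S)-(+)-terpinen-4-ol, (1S)-4-methyl-1-(propan-2-yl)cyclohex-3-en-1-ol | CC1=CC[C@](O)(C(C)C)CC1 | starting material
2 | tert-butyldimethylsilyl ether of 1 | CC1=CC[C@](O[Si](C)(C)C(C)(C)C)(C(C)C)CC1 | intermediate
3 | (S)-5-(tert-butyldimethylsilyloxy)-7,7-dimethoxy-5-(propan-2-yl)heptan-2-one | CC(=O)CC[C@@](O[Si](C)(C)C(C)(C)C)(C(C)C)CC(OC)OC | intermediate
4 | nitromethane | C[N+](=O)[O-] | starting material
5 | tertiary β-nitro alcohol (C-2 epimers; silyloxy carbon as in 3) | CC(O)(C[N+](=O)[O-])CC[C@@](O[Si](C)(C)C(C)(C)C)(C(C)C)CC(OC)OC | intermediate
6 | (E)-nitroalkene dimethyl acetal (nitro trans to the chain) | C/C(=C\[N+](=O)[O-])CC[C@@](O[Si](C)(C)C(C)(C)C)(C(C)C)CC(OC)OC | intermediate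
7 | (E)-nitroalkene methyl enol ether (enol ether E/Z mixture) | C/C(=C\[N+](=O)[O-])CC[C@@](O[Si](C)(C)C(C)(C)C)(C(C)C)C=COC | intermediate
8 | methallyltrimethylsilane, trimethyl(2-methylprop-2-en-1-yl)silane | CC(=C)C[Si](C)(C)C | starting material
9 | trans-fused cyclopenta-1,2-oxazine N-oxide (cyclic nitronate; methoxy acetal carbon cis to the silyloxy group, ring-fusion H trans to methyl) | COC1O[N+]([O-])=C[C@@]2(C)CC[C@@](O[Si](C)(C)C(C)(C)C)(C(C)C)[C@H]12 | intermediate (not isolated)
10 | tricyclic nitroso acetal (isoxazolidine fused at N–C8 of the oxazine; isoxazolidine carbon bearing methyl and trimethylsilylmethyl) | COC1ON2OC(C)(C[Si](C)(C)C)CC2[C@@]2(C)CC[C@@](O[Si](C)(C)C(C)(C)C)(C(C)C)[C@H]12 | intermediate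
11 | isoxazoline aldehyde (cyclopentane carbaldehyde; formyl cis to silyloxy and trans to the isoxazolinyl group) | C[Si](C)(C)CC1(C)CC(=NO1)[C@@]2(C)CC[C@@](O[Si](C)(C)C(C)(C)C)(C(C)C)[C@@H]2C=O | intermediate
12 | β-hydroxysilane keto aldehyde | C[Si](C)(C)CC(C)(O)CC(=O)[C@@]1(C)CC[C@@](O[Si](C)(C)C(C)(C)C)(C(C)C)[C@@H]1C=O | intermediate (not isolated)
13 | methallyl ketone aldehyde | CC(=C)CC(=O)[C@@]1(C)CC[C@@](O[Si](C)(C)C(C)(C)C)(C(C)C)[C@@H]1C=O | intermediate
14 | trans-fused hydroazulenone with C-4 hydroxyl (cis to H-3a) and exocyclic methylene at C-6 | O[C@H]2CC(=C)CC(=O)[C@@]3(C)CC[C@@](O[Si](C)(C)C(C)(C)C)(C(C)C)[C@H]23 | intermediate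
15 | 4-hydroxy-6-methyl enone, 3-O-silyl | O[C@H]2CC(C)=CC(=O)[C@@]3(C)CC[C@@](O[Si](C)(C)C(C)(C)C)(C(C)C)[C@H]23 | intermediate
16 | 4-methoxybenzoyl chloride | COc1ccc(cc1)C(Cl)=O | starting material
17 | 3-O-tert-butyldimethylsilyl ether of the target | COc1ccc(C(=O)O[C@H]2CC(C)=CC(=O)[C@@]3(C)CC[C@@](O[Si](C)(C)C(C)(C)C)(C(C)C)[C@H]23)cc1 | intermediate
18 | (3R,3aS,4S,8aS)-3-hydroxy-6,8a-dimethyl-8-oxo-3-(propan-2-yl)-1,2,3,3a,4,5,8,8a-octahydroazulen-4-yl 4-methoxybenzoate | COc1ccc(C(=O)O[C@H]2CC(C)=CC(=O)[C@@]3(C)CC[C@@](O)(C(C)C)[C@H]23)cc1 | target

## Step count and risks

Total step count: 12. Longest linear sequence: 12 steps (from 1).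

**Step 6 (key step).** The [3+2] stage may be too slow for the hindered nitronate (its dipole carbon sits next to the quaternary C-8a), so that the nitronate decomposes before it is trapped. The tether may also fold syn in the [4+2] stage, giving the cis ring fusion and thereby the wrong C-8a configuration relative to C-3.
Fallback: it sets out from 7 and comes back at 11. Compound 7 is heated alone in toluene to nitronate 9, which is hydrolysed in a weakly acidic buffer to the γ-nitro aldehyde F1. Slow addition of phenyl isocyanate and Et3N to F1 in the presence of excess 8 dehydrates the primary nitro group to the nitrile oxide, a far more reactive dipole, which adds to 8 to give isoxazoline 11 directly.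

**Step 7.** The acid may open the nitroso acetal by other paths: loss of silicon with cleavage of the isoxazolidine C–O bond, or N–O heterolysis on the wrong side. The tertiary silyl ether may also be lost.
Fallback: it sets out from 7, avoids the nitroso acetal and comes back at 13. The γ-nitro aldehyde F1 is made as in the first fallback. Its nitronate is C-allylated with 2-methylallyl methyl carbonate and Pd(PPh3)4 (Tsuji–Trost reaction), which should stop after one allylation at the neopentyl-type carbon, to give the C-methallylated nitro aldehyde F2. A Nef reaction (NaOMe, then TiCl3 in NH4OAc buffer) converts the secondary nitro group into the ketone of 13.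

**Step 9.** The Lewis acid may promote enolisation of the β,γ-unsaturated ketone and aldol closure to a five-membered ring, or alkene migration into conjugation before the ene reaction. Facial selectivity at C-4 may be poor.
Fallback: it sets out from 13 and comes back at 15. DBU isomerises 13 to the conjugated enone aldehyde F3. KOtBu in tBuOH/THF then forms the dienolate (C-8a is quaternary, so only γ-deprotonation is possible), which closes ring B by a reversible intramolecular vinylogous aldol reaction. Under thermodynamic control this should give the trans-fused product with the equatorial C-4 hydroxyl, that is 15.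

Further compounds
F1 | step 6 | γ-nitro aldehyde (2-methyl-2-(nitromethyl)cyclopentane carbaldehyde; formyl trans to the nitromethyl group and cis to silyloxy) | [O-][N+](=O)C[C@@]1(C)CC[C@@](O[Si](C)(C)C(C)(C)C)(C(C)C)[C@@H]1C=O
F2 | step 7 | C-methallylated nitro aldehyde (nitro carbon epimers) | CC(=C)CC([N+](=O)[O-])[C@@]1(C)CC[C@@](O[Si](C)(C)C(C)(C)C)(C(C)C)[C@@H]1C=O
F3 | step 9 | conjugated enone aldehyde (3-methylbut-2-enoyl ketone) | CC(C)=CC(=O)[C@@]1(C)CC[C@@](O[Si](C)(C)C(C)(C)C)(C(C)C)[C@@H]1C=O
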